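Everything rests on cutting the bond between the ring A benzylic carbon (C7) and lactone carbon C4, together with the neighbouring C3–C7' bond. The key step exploits the vicinal trans pair C3/C4 of the γ-butyrolactone ring, each carrying an arylmethyl group, which is the footprint of a butenolide C3=C4 double bond. In one operation a lithiated ring A dithiane (C7 as acyl anion equivalent) adds to C4 of (5R)-menthyloxybutenolide, and the enolate is benzylated at C3 by the ring B/ring C bromide, whose syn-1,3-diol stems from an Evans aldol. The temporary C5 menthyloxy group, absent from the target, sets both lactone stereocentres and is excised afterwards.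

Key step: step 10

Assumption: compounds 1, 5, 8, 15 and the Reformatsky reagent of step 2 are taken as commercially available. Labels used are lactone O1, C2 (C=O), C3, C4, C5; C7 and C7' for the benzylic CH2 groups of rings A and B; and C7'' (carbinol), C8'' (methine), C9'' (CH2OH) for the chain between rings B and C.

Step 1
Reactants: 1 methyl 3-bromo-4-hydroxy-5-methoxybenzoate (methyl 5-bromovanillate)
Product: 2 methyl 4-(benzyloxy)-3-bromo-5-methoxybenzoate
Conditions: BnBr, K2CO3, DMF, 60 °C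
Reagents that add atoms: benzyl bromide, BrCc1ccccc1
Why: Williamson ether synthesis in which the acidic phenoxide is alkylated on oxygen, giving a benzyl ether that should survive every step up to the final hydrogenolysis.

Step 2
Reactants: 2 methyl 4-(benzyloxy)-3-bromo-5-methoxybenzoate
Product: 3 methyl 4-(benzyloxy)-3-(2-tert-butoxy-2-oxoethyl)-5-methoxybenzoate
Conditions: BrZnCH2CO2t-Bu, Pd2(dba)3 (cat.), XPhos (cat.), THF, 65 °C
Reagents that add atoms: (2-tert-butoxy-2-oxoethyl)zinc bromide, CC(C)(C)OC(=O)C[Zn]Br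
Why: Negishi-type α-arylation of a Reformatsky reagent, in which oxidative addition of zerovalent palladium into C–Br, transmetalation with the neutral zinc enolate and reductive elimination install the acetate arm without touching the methyl benzoate.

Step 3
Reactants: 3 methyl 4-(benzyloxy)-3-(2-tert-butoxy-2-oxoethyl)-5-methoxybenzoate
Product: 4 [2-(benzyloxy)-3-methoxy-5-(methoxycarbonyl)phenyl]acetic acid
Conditions: TFA, CH2Cl2, rt
Reagents that add atoms: none
Why: Acid-mediated tert-butyl ester cleavage through the tert-butyl cation frees the aliphatic acid while the methyl benzoate and the aryl benzyl ether stay intact.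

Step 4
Reactants: 4 [2-(benzyloxy)-3-methoxy-5-(methoxycarbonyl)phenyl]acetic acid; 5 (4S)-4-benzyl-1,3-oxazolidin-2-one
Product: 7 methyl 4-(benzyloxy)-3-{2-[(4S)-4-benzyl-2-oxo-1,3-oxazolidin-3-yl]-2-oxoethyl}-5-methoxybenzoate, via mixed pivalic anhydride 6 (not isolated)
Conditions: PivCl, Et3N, THF, −20 °C; then LiCl, 5, −20 °C to rt
Reagents that add atoms: none
Why: Mixed-anhydride N-acylation of an Evans oxazolidinone, in which the LiCl-activated auxiliary attacks the less hindered arylacetyl carbonyl of 6 and its own stereocentre is not involved.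

Step 5
Reactants: 7 methyl 4-(benzyloxy)-3-{2-[(4S)-4-benzyl-2-oxo-1,3-oxazolidin-3-yl]-2-oxoethyl}-5-methoxybenzoate; 8 4-(benzyloxy)-3-methoxybenzaldehyde (O-benzylvanillin)
Product: 10 methyl 4-(benzyloxy)-3-{(2S,3S)-1-[(4S)-4-benzyl-2-oxo-1,3-oxazolidin-3-yl]-3-[4-(benzyloxy)-3-methoxyphenyl]-3-hydroxy-1-oxopropan-2-yl}-5-methoxybenzoate (syn aldol adduct), via boron enolate 9 (not isolated)
Conditions: Bu2BOTf, i-Pr2NEt, CH2Cl2, 0 °C; 8, −78 to 0 °C; then pH 7 buffer, MeOH, H2O2, 0 °C
Reagents that add atoms: none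
Why: Evans syn aldol reaction in which the Z boron enolate 9 reacts through a Zimmerman–Traxler chair with the dipole-opposed (S)-benzyl auxiliary shielding one face, which should set C8'' and C7'' together as the (2S,3S) syn adduct.

Step 6
Reactants: 10 syn aldol adduct
Product: 11 (1S,2R)-2-[2-(benzyloxy)-5-(hydroxymethyl)-3-methoxyphenyl]-1-[4-(benzyloxy)-3-methoxyphenyl]propane-1,3-diol
Conditions: LiBH4 (excess), MeOH, THF, 0 to 45 °C
Reagents that add atoms: none
Why: Reductive auxiliary removal with LiBH4, where the imide carbonyl is reduced first in the cold (which shuts off retro-aldol) and the methyl benzoate on warming, with neither stereocentre touched (C8'' becomes R only through a change of CIP priorities).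

Step 7
Reactants: 11 (1S,2R)-triol
Product: 12 {4-(benzyloxy)-3-[(4S,5R)-4-[4-(benzyloxy)-3-methoxyphenyl]-2,2-dimethyl-1,3-dioxan-5-yl]-5-methoxyphenyl}methanol
Conditions: Me2C(OMe)2, PPTS (cat.), CH2Cl2, rt
Reagents that add atoms: 2,2-dimethoxypropane, COC(C)(C)OC
Why: Acid-catalysed transketalisation in which only the 1,3-diol can close a six-membered isopropylidene ketal (a cis-4,5-diaryl-1,3-dioxane), so the primary benzylic alcohol on ring B is left free.

Step 8
Reactants: 12 dioxanyl benzylic alcohol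
Product: 13 (4S,5R)-5-[2-(benzyloxy)-5-(bromomethyl)-3-methoxyphenyl]-4-[4-(benzyloxy)-3-methoxyphenyl]-2,2-dimethyl-1,3-dioxane
Conditions: CBr4, PPh3, 2,6-lutidine (buffer), CH2Cl2, −10 °C; used without storage
Reagents that add atoms: carbon tetrabromide, BrC(Br)(Br)Br
Why: Appel reaction, an SN2 displacement of the alkoxyphosphonium ion by bromide under buffered, essentially neutral conditions that should spare the ketal.

Step 9
Reactants: 8 4-(benzyloxy)-3-methoxybenzaldehyde
Product: 14 2-[4-(benzyloxy)-3-methoxyphenyl]-1,3-dithiane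
Conditions: HS(CH2)3SH, BF3·OEt2 (cat.), CH2Cl2, 0 °C to rt
Reagents that add atoms: propane-1,3-dithiol, SCCCS
Why: Lewis acid catalysed dithioacetalisation turns the aldehyde carbon (the future C7) into a Corey–Seebach acyl anion equivalent.

Step 10
Reactants: 14 2-[4-(benzyloxy)-3-methoxyphenyl]-1,3-dithiane; 15 (5R)-5-[(1R,2S,5R)-menthyloxy]furan-2(5H)-one; 13 ring B/ring C benzylic bromide
Product: 18 (3R,4R,5R)-3-{4-(benzyloxy)-3-[(4S,5R)-4-[4-(benzyloxy)-3-methoxyphenyl]-2,2-dimethyl-1,3-dioxan-5-yl]-5-methoxybenzyl}-4-{2-[4-(benzyloxy)-3-methoxyphenyl]-1,3-dithian-2-yl}-5-[(1R,2S,5R)-menthyloxy]dihydrofuran-2(3H)-one, via lithiated dithiane 16 (not isolated), via lithium enolate 17 (not isolated)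
Conditions: 14, n-BuLi, THF, −78 to −20 °C; 15, −78 °C; then 13, DMPU, −78 to −20 °C
Reagents that add atoms: none
Why: Tandem conjugate addition–enolate alkylation (three-component coupling with Corey–Seebach umpolung): n-BuLi converts 14 into the soft aryl- and sulfur-stabilised carbanion 16, which adds 1,4 to 15 and forms the C7–C4 bond, and the lithium enolate 17 is then benzylated at C3 by 13 in a DMPU-promoted SN2 reaction. The closest known reaction type is the addition of lithiated aryl dithioacetals to 2(5H)-furanones and 5-alkoxy-2(5H)-furanones with in situ trapping by benzylic bromides, the standard entry to dibenzylbutyrolactone lignans. No ring is closed, since the lactone ring is brought in intact. C4 is controlled by the C5 menthyloxy group, which blocks one face of the flat butenolide so that 16 enters anti to it (4,5-trans), and C3 is controlled by the bulky C4 dithianyl group, which sends 13 to the opposite face of 17 (3,4-trans), giving 3R,4R. The step needs 1,4- over 1,2-addition, secured by the delocalised carbanion at −78 °C, and single C-alkylation, secured by the reactive primary benzylic bromide and by a hindered product that is not enolised again. The ketal, the benzyl ethers and the two stereocentres of 13 are inert to the enolate.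

Step 11
Reactants: 18 three-component adduct
Product: 19 (3R,4R,5R)-3-{4-(benzyloxy)-3-[(4S,5R)-4-[4-(benzyloxy)-3-methoxyphenyl]-2,2-dimethyl-1,3-dioxan-5-yl]-5-methoxybenzyl}-4-[4-(benzyloxy)-3-methoxybenzyl]-5-[(1R,2S,5R)-menthyloxy]dihydrofuran-2(3H)-one
Conditions: NiCl2·6H2O, NaBH4, MeOH–THF, 0 °C
Reagents that add atoms: none
Why: Reductive desulfurisation with nickel boride (Ni2B) made in situ cleaves both benzylic C–S bonds to leave the C7 methylene group, while aryl benzyl ethers, ketal and lactone acetal are expected to survive at 0 °C.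

Step 12
Reactants: 19 desulfurised lactone acetal
Product: 23 (3R,4R)-3-{4-(benzyloxy)-3-[(1S,2R)-1-[4-(benzyloxy)-3-methoxyphenyl]-1,3-dihydroxypropan-2-yl]-5-methoxybenzyl}-4-[4-(benzyloxy)-3-methoxybenzyl]dihydrofuran-2(3H)-one, via aldehyde acid 20 (not isolated), via hydroxy acid 21 (not isolated), via lactone acetonide 22 (not isolated)
Conditions: KOH, NaBH4, EtOH–H2O, rt; EtOH evaporated; then 1 M HCl, THF, rt
Reagents that add atoms: none
Why: Saponification–borohydride reduction–lactonisation sequence in which hydroxide opens the pseudo-ester to menthol and aldehyde 20, borohydride reduces 20 to 21 faster than C4 can enolise, and alcohol-free aqueous acid then closes lactone 22 and hydrolyses the isopropylidene ketal at room temperature, where non-phenolic benzylic alcohols of this type should not ionise.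

Step 13
Reactants: 23 tri-O-benzyl lactone diol
Product: 24 (3R,4R)-3-{3-[(1S,2R)-1,3-dihydroxy-1-(4-hydroxy-3-methoxyphenyl)propan-2-yl]-4-hydroxy-5-methoxybenzyl}-4-(4-hydroxy-3-methoxybenzyl)dihydrofuran-2(3H)-one (target)
Conditions: H2 (1 atm), Pd/C, EtOAc–EtOH, rt
Reagents that add atoms: none
Why: Catalytic hydrogenolysis of the three aryl benzyl ethers under neutral conditions should be faster than cleavage of the secondary C7''–OH bond, so the reaction is stopped after three equivalents of hydrogen are taken up.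

Compound list
1 | methyl 3-bromo-4-hydroxy-5-methoxybenzoate | COC(=O)c1cc(Br)c(O)c(OC)c1 | starting material
2 | methyl 4-(benzyloxy)-3-bromo-5-methoxybenzoate | COC(=O)c1cc(Br)c(OCc2ccccc2)c(OC)c1 | intermediate
3 | methyl 4-(benzyloxy)-3-(2-tert-butoxy-2-oxoethyl)-5-methoxybenzoate | COC(=O)c1cc(OC)c(OCc2ccccc2)c(CC(=O)OC(C)(C)C)c1 | intermediate
4 | [2-(benzyloxy)-3-methoxy-5-(methoxycarbonyl)phenyl]acetic acid | COC(=O)c1cc(OC)c(OCc2ccccc2)c(CC(=O)O)c1 | intermediate
5 | (4S)-4-benzyl-1,3-oxazolidin-2-one | O=C1N[C@@H](Cc2ccccc2)CO1 | starting material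
6 | arylacetic pivalic mixed anhydride of 4 | COC(=O)c1cc(OC)c(OCc2ccccc2)c(CC(=O)OC(=O)C(C)(C)C)c1 | intermediate
7 | (4S)-N-arylacetyl oxazolidinone | COC(=O)c1cc(OC)c(OCc2ccccc2)c(CC(=O)N3[C@@H](Cc4ccccc4)COC3=O)c1 | intermediate
8 | 4-(benzyloxy)-3-methoxybenzaldehyde | COc1cc(C=O)ccc1OCc2ccccc2 | starting material
9 | (Z)-dibutylboron enolate of 7 | CCCCB(CCCC)O/C(=C\c1cc(C(=O)OC)cc(OC)c1OCc2ccccc2)N3[C@@H](Cc4ccccc4)COC3=O | intermediate
10 | (2S,3S) syn aldol adduct on the (4S) auxiliary | COC(=O)c1cc(OC)c(OCc2ccccc2)c(c1)[C@H](C(=O)N3[C@@H](Cc4ccccc4)COC3=O)[C@H](O)c5ccc(OCc6ccccc6)c(OC)c5 | intermediate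
11 | (1S,2R)-triol | OCc1cc(OC)c(OCc2ccccc2)c(c1)[C@H](CO)[C@H](O)c3ccc(OCc4ccccc4)c(OC)c3 | intermediate
12 | (4S,5R)-dioxanyl benzylic alcohol | OCc1cc(OC)c(OCc2ccccc2)c(c1)[C@@H]3COC(C)(C)O[C@@H]3c4ccc(OCc5ccccc5)c(OC)c4 | intermediate
13 | (4S,5R)-dioxanyl benzylic bromide | BrCc1cc(OC)c(OCc2ccccc2)c(c1)[C@@H]3COC(C)(C)O[C@@H]3c4ccc(OCc5ccccc5)c(OC)c4 | intermediate
14 | 2-[4-(benzyloxy)-3-methoxyphenyl]-1,3-dithiane | COc1cc(ccc1OCc2ccccc2)C3SCCCS3 | intermediate
15 | (5R)-5-[(1R,2S,5R)-menthyloxy]furan-2(5H)-one | CC(C)[C@@H]1CC[C@@H](C)C[C@H]1O[C@H]2C=CC(=O)O2 | starting material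
16 | 2-lithio-2-[4-(benzyloxy)-3-methoxyphenyl]-1,3-dithiane | [Li]C1(SCCCS1)c2ccc(OCc3ccccc3)c(OC)c2 | intermediate
17 | lithium enolate of the (4R,5R) conjugate adduct | CC(C)[C@@H]1CC[C@@H](C)C[C@H]1O[C@@H]2OC(O[Li])=C[C@H]2C3(SCCCS3)c4ccc(OCc5ccccc5)c(OC)c4 | intermediate
18 | (3R,4R,5R) three-component adduct | CC(C)[C@@H]1CC[C@@H](C)C[C@H]1O[C@@H]2OC(=O)[C@H](Cc3cc(OC)c(OCc4ccccc4)c(c3)[C@@H]5COC(C)(C)O[C@@H]5c6ccc(OCc7ccccc7)c(OC)c6)[C@H]2C3(SCCCS3)c4ccc(OCc5ccccc5)c(OC)c4 | intermediate
19 | (3R,4R,5R) desulfurised lactone acetal | CC(C)[C@@H]1CC[C@@H](C)C[C@H]1O[C@@H]2OC(=O)[C@H](Cc3cc(OC)c(OCc4ccccc4)c(c3)[C@@H]5COC(C)(C)O[C@@H]5c6ccc(OCc7ccccc7)c(OC)c6)[C@H]2Cc3ccc(OCc4ccccc4)c(OC)c3 | intermediate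
20 | (2R,3R)-2,3-bis(arylmethyl)-4-oxobutanoic acid | OC(=O)[C@H](Cc1cc(OC)c(OCc2ccccc2)c(c1)[C@@H]3COC(C)(C)O[C@@H]3c4ccc(OCc5ccccc5)c(OC)c4)[C@@H](Cc6ccc(OCc7ccccc7)c(OC)c6)C=O | intermediate
21 | (2R,3R)-2,3-bis(arylmethyl)-4-hydroxybutanoic acid | OC(=O)[C@H](Cc1cc(OC)c(OCc2ccccc2)c(c1)[C@@H]3COC(C)(C)O[C@@H]3c4ccc(OCc5ccccc5)c(OC)c4)[C@@H](Cc6ccc(OCc7ccccc7)c(OC)c6)CO | intermediate
22 | (3R,4R)-lactone acetonide | COc1cc(C[C@H]2COC(=O)[C@@H]2Cc3cc(OC)c(OCc4ccccc4)c(c3)[C@@H]5COC(C)(C)O[C@@H]5c6ccc(OCc7ccccc7)c(OC)c6)ccc1OCc8ccccc8 | intermediate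
23 | (3R,4R)-tri-O-benzyl lactone diol | COc1cc(C[C@H]2COC(=O)[C@@H]2Cc3cc(OC)c(OCc4ccccc4)c(c3)[C@H](CO)[C@H](O)c5ccc(OCc6ccccc6)c(OC)c5)ccc1OCc7ccccc7 | intermediate
24 | target CNP0317849.1 | COc1cc(C[C@H]2COC(=O)[C@@H]2Cc2cc(OC)c(O)c([C@H](CO)[C@H](O)c3ccc(O)c(OC)c3)c2)ccc1O | target

Total step count: 13. Longest linear sequence: 12 steps (steps 1–8 and 10–13).

Steps most likely to fail

Step 10. The crowded enolate 17 may be alkylated too slowly. Proton transfer, retro-Michael loss of the dithiane anion or decay of the labile bromide could then compete.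
- The fallback sets out from 14 and 15 and separates the two bond formations.
- Enolate 17 is quenched with aqueous NH4Cl to give the C3-unsubstituted (4R,5R) conjugate adduct F1.
- Desulfurisation with NiCl2·6H2O/NaBH4 gives the (4R,5R)-4-arylmethyl-5-menthyloxy lactone F2.
- The much less hindered enolate of F2 (LiHMDS, THF, −78 °C) is alkylated with 13 anti to the C4 substituent.
- The fallback comes back to the route at 19.

Step 12. C4 may partly epimerise through enolisation of the transient aldehyde in base, and C7'' may ionise during the acid stage.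
- The fallback sets out from 13 and 14 and avoids the acetal excision altogether.
- Carbanion 16 is added to achiral commercial furan-2(5H)-one and the enolate is trapped with 13.
- Because 13 is enantiopure, the two trans products are diastereomers: the (3R,4R) dithianyl lactone acetonide F3 and its (3S,4S) isomer F4. They are separated by chromatography.
- Desulfurisation of F3 with NiCl2·6H2O/NaBH4 gives 22, which is now isolated.
- The ketal of 22 is removed separately with 80% aqueous AcOH at 40 °C.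
- The fallback comes back to the route at 23.

Step 5. The addition may be slow because of the ortho benzyloxy group, and retro-aldol equilibration of the α-aryl aldolate may erode the syn selectivity.
- The fallback sets out from 4. It forms the C7''–C8'' bond by acylation and sets C7'' by reduction.
- Acid 4 is coupled (PivCl, Et3N, LiCl) with commercial (4R)-4-benzyl-1,3-oxazolidin-2-one to give the (4R) imide F5.
- The chelated Z lithium enolate of F5 (LiHMDS, THF, −78 °C) is C-acylated with 4-(benzyloxy)-3-methoxybenzoyl chloride on the face opposite the auxiliary benzyl group, giving the (2S) β-keto imide F6.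
- Chelation-controlled reduction with Zn(BH4)2 (CH2Cl2–Et2O, −20 °C) should give the (2S,3S) syn β-hydroxy imide F7.
- LiBH4 reduction as in step 6 brings the fallback back to the route at 11.

Further compounds
F1 | step 10 | (4R,5R)-4-{2-[4-(benzyloxy)-3-methoxyphenyl]-1,3-dithian-2-yl}-5-[(1R,2S,5R)-menthyloxy]dihydrofuran-2(3H)-one | CC(C)[C@@H]1CC[C@@H](C)C[C@H]1O[C@@H]2OC(=O)C[C@H]2C3(SCCCS3)c4ccc(OCc5ccccc5)c(OC)c4
F2 | step 10 | (4R,5R)-4-[4-(benzyloxy)-3-methoxybenzyl]-5-[(1R,2S,5R)-menthyloxy]dihydrofuran-2(3H)-one | CC(C)[C@@H]1CC[C@@H](C)C[C@H]1O[C@@H]2OC(=O)C[C@H]2Cc3ccc(OCc4ccccc4)c(OC)c3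
F3 | step 12 | (3R,4R) dithianyl lactone acetonide | COc1cc(ccc1OCc2ccccc2)C3(SCCCS3)[C@H]4COC(=O)[C@@H]4Cc5cc(OC)c(OCc6ccccc6)c(c5)[C@@H]7COC(C)(C)O[C@@H]7c8ccc(OCc9ccccc9)c(OC)c8
F4 | step 12 | (3S,4S) dithianyl lactone acetonide (separated diastereomer) | COc1cc(ccc1OCc2ccccc2)C3(SCCCS3)[C@@H]4COC(=O)[C@H]4Cc5cc(OC)c(OCc6ccccc6)c(c5)[C@@H]7COC(C)(C)O[C@@H]7c8ccc(OCc9ccccc9)c(OC)c8
F5 | step 5 | (4R)-N-arylacetyl oxazolidinone | COC(=O)c1cc(OC)c(OCc2ccccc2)c(CC(=O)N3[C@H](Cc4ccccc4)COC3=O)c1
F6 | step 5 | (2S) β-keto imide on the (4R) auxiliary | COC(=O)c1cc(OC)c(OCc2ccccc2)c(c1)[C@H](C(=O)N3[C@H](Cc4ccccc4)COC3=O)C(=O)c5ccc(OCc6ccccc6)c(OC)c5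
F7 | step 5 | (2S,3S) syn β-hydroxy imide on the (4R) auxiliary | COC(=O)c1cc(OC)c(OCc2ccccc2)c(c1)[C@H](C(=O)N3[C@H](Cc4ccccc4)COC3=O)[C@H](O)c5ccc(OCc6ccccc6)c(OC)c5
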